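The data are simulated for substances that don't exist.

Follow the reagent.

the same everywhere: solid substrate 0.050 M; reagent 1.05 equiv
- spring: temperature 25 °C; the very flask that is asked about, followed so far
- dawn: temperature 31 °C; run made earlier
- flask: temperature 25 °C; time 4.0 min

- spring (time / min: target / %, solid substrate / %): 0.250: 5, 81; 0.417: 15, 66; 0.667: 25, 60; 1.33: 39, 23; 2.00: 47, 4; 3.00: 53, 4
- dawn (time / min: target / %, solid substrate / %): 0.250: 6, 84; 0.417: 16, 69; 0.667: 26, 59; 1.33: 45, 23; 2.00: 47, 8; 3.00: 39, 0

(each reading ± 2 percentage points)

- Saturday's: at 4.0 min raise the temperature by 15 K, then wait 80 s
- Tuesday's: at 4.0 min add reagent, 100 % of the amount charged, then wait 80 s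
- Monday's: change nothing and wait 80 s more

- a species is counted by the solid substrate in it: one side product counts as two
- amounts and yields of target count solid product too
- given per volume of solution although it is solid: solid substrate, solid product
- the volume of additions can be left aside
- the earlier runs were read with a standard deviation of 2 percentage points
- candidate steps: solid substrate <-> dissolved substrate; dissolved substrate + reagent -> target; dissolved substrate + target -> side product; solid product <-> target; 2 reagent -> self-condensation product
- at the start none of the solid substrate is in solution

- target, in percent of the solid substrate first charged, at 4.0 min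
- the remedy with the largest gain of target, or "none" below 2 percentage points (Saturday's / Tuesday's / Monday's / none)
- target present, in percent of the solid substrate first charged, after Tuesday's
- target present, in percent of the solid substrate first charged, after Monday's

In the spring flask at 3.00 min, the target reads 53 % and the solid substrate 4 %. The rest of the charge is elsewhere in solution, as dissolved substrate or side product:

pool = 43.0 %

Yet the target gains 6 percentage points in the 1.00 min after 2.00 min, and it gained 8 points in the 0.670 min before. Substrate is waiting, so I suspect its partner. Self-condensation may be taking the reagent, which would make it the limiting reagent despite its excess. I divide the rate of target formation by the rate of reagent loss. Time drops out. I take the whole reagent charge as used by 3.00 min, which is my assumption, and the readings give: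

φ = target / reagent charged = 53 % / 1.05 equiv = 0.505

So φ is the reagent yield, the fraction of the charged reagent that ends as target.

With φ held, I expect the spring flask to stay near 53 % at 4.0 min. Tuesday's fresh charge, at the same φ, buys:

0.505 × 1.05 equiv × 100 % = 53.0 %

That is more than the pool, so my ceiling is 96.0 %.

Is one number enough? No. In the dawn flask, the target falls from 47 % to 39 % after 2.00 min, and φ does not count such losses. I therefore expect no gain from Monday's or Saturday's, and I choose Tuesday's.

The forecast gives 55 % (50 % to 59 %) and picks Tuesday's. It puts Tuesday's at 73 % (62 % to 83 %) and Monday's at 55 % (48 % to 60 %). Its ground: “Slowing formation suggests self-condensation has nearly used up the reagent”.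

The flask gives 50.7 %, and Tuesday's is best. Tuesday's reaches 84.2 %, which is 11 points above the forecast, and Monday's falls to 48.5 %.

    solid substrate ⇌ dissolved substrate, rate k1*(cs1 - [dissolved substrate]) while solid is left; crystals form when [dissolved substrate] > cs1 (solubility = 28.0 mM, k = 0.0250 s⁻¹)
    dissolved substrate + reagent → target (k = 1.40 M⁻¹ s⁻¹, Ea = 62.0 kJ mol⁻¹)
    dissolved substrate + target → side product (k = 0.0460 M⁻¹ s⁻¹, Ea = 55.0 kJ mol⁻¹)
    solid product ⇌ target, rate k4*(cs4 - [target]) while solid is left; crystals form when [target] > cs4 (solubility = 18.0 mM, k = 0.490 s⁻¹)
    2 reagent → self-condensation product (k = 0.200 M⁻¹ s⁻¹, Ea = 66.0 kJ mol⁻¹)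
    (constants at 25 °C)

Self-condensation and the low solubility of the dissolved substrate are part of the reason for the stall: removed singly, they lift the target at 4.0 min from 50.7 % to 90.9 % and 79.6 %. Self-condensation is also part of the reason for Tuesday's gain, which is 4.2 points without it and 33 points with it. The 53.0 % priced by φ exceeds the 37.2 % of dissolved substrate present, and Tuesday's gain of 33 points stays below that amount. Adding back to the target the half of the side product that passed through it, φ in this flask at 4.0 min is 0.541, where I read 0.505 earlier. The same count in the repeat at 40 °C gives 0.380, lower than in this flask, and the target in that repeat stands at 22.9 %.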